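**Retrosynthetic overview**
1. Feature: ring B, the aryl group on benzofuran C2, is a pentasubstituted resorcinol (C1' junction, C2' prenyl, C3' OH, C4' H, C5' pyran O, C6' pyran CH2). Its hindered C1' lies between C2' and C6', so C1'/C6' are taken as the two carbons of an alkyne and C2'–C5' as a γ-prenylated acetoacetate diene.
2. Backwards: the silyl ethers come off, the chroman C4 methylene comes from a chromanone C=O, the pyran O–C(Me)2 bond from an oxa-Michael addition, and ring B (C1'–C2', C5'–C6') from a Diels–Alder aromatization on a benzofuran-2-yl ynone.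
3. The ynone comes from Sonogashira coupling of a 2-bromobenzofuran followed by oxidation. The furan ring comes from C–O closure of a 2-(2,2-dibromovinyl)phenol whose only free OH lies next to the side chain.
4. The stereocentre comes from a sparteine-controlled lithiation–borylation on a phloroglucinol-derived aryl boronate, followed by a stereoretentive Zweifel olefination.
5. Ring order: ring A (phloroglucinol, bought), furan ring (step 10), ring B (step 17), pyran ring (step 18).

Key step: step 17

Assumption: the [C@@H] centre is read as (R) (aryl > isopropenyl > methyl > H), and (+)-sparteine is taken as a purchasable reagent.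

Abbreviations: TBS = tert-butyldimethylsilyl, MOM = methoxymethyl, pin = pinacolato.

**Step 1**
Reactants: 1 phloroglucinol
Product: 2 1,3,5-tris(methoxymethoxy)benzene
Conditions: MOMCl, NaH, DMF, 0 °C to rt
Reagents that add atoms: chloromethyl methyl ether, COCCl
Why: Williamson-type O-alkylation of the triphenoxide gives the tris-acetal, whose OMOM groups direct both later ring lithiations.

**Step 2**
Reactants: 2 1,3,5-tris(methoxymethoxy)benzene
Product: 4 2-[2,4,6-tris(methoxymethoxy)phenyl]-4,4,5,5-tetramethyl-1,3,2-dioxaborolane, via aryllithium 3 (not isolated)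
Conditions: n-BuLi, THF, 0 °C; then iPrOBpin, −78 °C to rt
Reagents that add atoms: 2-isopropoxy-4,4,5,5-tetramethyl-1,3,2-dioxaborolane, CC(C)OB1OC(C)(C)C(C)(C)O1
Why: Directed ortho-metalation takes a ring C–H between two OMOM groups (all three positions are equivalent), and the aryllithium is trapped by the borate ester.

**Step 3**
Reactants: 5 2,4,6-triisopropylbenzoic acid; 6 iodoethane
Product: 7 ethyl 2,4,6-triisopropylbenzoate
Conditions: K2CO3, DMF, rt
Reagents that add atoms: none
Why: SN2 O-alkylation of the carboxylate avoids the hindered carbonyl carbon and gives the precursor of the chiral carbenoid.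

**Step 4**
Reactants: 7 ethyl 2,4,6-triisopropylbenzoate; 4 aryl pinacol boronate
Product: 10 (S)-4,4,5,5-tetramethyl-2-{1-[2,4,6-tris(methoxymethoxy)phenyl]ethyl}-1,3,2-dioxaborolane, via lithiated benzoate 8 (not isolated), via boronate complex 9 (not isolated)
Conditions: 7, s-BuLi, (+)-sparteine, Et2O, −78 °C; then 4, −78 °C; then reflux
Reagents that add atoms: none
Why: In this lithiation–borylation, s-BuLi/(+)-sparteine removes the pro-R hydrogen to give the configurationally stable (R)-carbenoid 8, which binds boron with retention, and the electron-rich aryl group then migrates anti to the benzoate with inversion, so the diamine sets the benzylic centre as (S).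

**Step 5**
Reactants: 10 (S)-benzylic pinacol boronate; 11 2-bromopropene
Product: 15 (R)-1,3,5-tris(methoxymethoxy)-2-(3-methylbut-3-en-2-yl)benzene, via isopropenyllithium 12 (not isolated), via alkenylboronate complex 13 (not isolated), via iodoalkyl boronic ester 14 (not isolated)
Conditions: 11, t-BuLi, Et2O, −78 °C; then 10, THF, −78 °C; I2, THF, −78 °C; NaOMe, MeOH, −78 °C to rt
Reagents that add atoms: none
Why: In this Zweifel olefination, iodine activates the alkenyl boronate, the benzylic carbon migrates with retention of configuration, and methoxide-induced elimination of boron and iodide gives the 1,1-disubstituted alkene, the descriptor changing to (R) only through the priority rules.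

**Step 6**
Reactants: 15 (R)-tris-MOM arene
Product: 17 2,4,6-tris(methoxymethoxy)-3-[(2R)-3-methylbut-3-en-2-yl]benzaldehyde, via aryllithium 16 (not isolated)
Conditions: n-BuLi, THF, −20 to 0 °C; then DMF
Reagents that add atoms: N,N-dimethylformamide, CN(C)C=O
Why: Directed ortho-metalation and formylation work here because the ring C–H between two OMOM groups is metalated far faster than the tertiary benzylic C–H, whose anion cannot become coplanar with the di-ortho-substituted ring, so the stereocentre should stay intact.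

**Step 7**
Reactants: 17 tris-MOM aldehyde
Product: 18 2,4,6-trihydroxy-3-[(2R)-3-methylbut-3-en-2-yl]benzaldehyde
Conditions: HCl (1.25 M in MeOH), 0 °C to rt
Reagents that add atoms: none
Why: Acid-catalysed acetal methanolysis cleaves aryl MOM ethers ortho and para to a formyl group under conditions in common use for o-prenylated acylphloroglucinols, so the isopropenyl group should not be protonated.

**Step 8**
Reactants: 18 trihydroxy aldehyde
Product: 19 4,6-bis[(tert-butyldimethylsilyl)oxy]-2-hydroxy-3-[(2R)-3-methylbut-3-en-2-yl]benzaldehyde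
Conditions: TBSCl (2.1 equiv), imidazole, CH2Cl2–DMF, 0 °C
Reagents that add atoms: tert-butyldimethylsilyl chloride, CC(C)(C)[Si](C)(C)Cl
Why: Silylation is regioselective because the non-chelated 4-OH and the less hindered 6-OH react, while the 2-OH, hydrogen-bonded to the aldehyde and wedged between CHO and the branched side chain, stays free and so becomes the furan oxygen.

**Step 9**
Reactants: 19 bis-TBS salicylaldehyde
Product: 20 3,5-bis[(tert-butyldimethylsilyl)oxy]-2-(2,2-dibromovinyl)-6-[(2R)-3-methylbut-3-en-2-yl]phenol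
Conditions: CBr4, PPh3, Zn, CH2Cl2, rt (reagent preformed); then 19, 0 °C to rt
Reagents that add atoms: carbon tetrabromide, BrC(Br)(Br)Br
Why: The zinc variant of the Ramirez (Corey–Fuchs) dibromoolefination avoids Ph3PBr2 and HBr, so the silyl ethers, the free phenol and the alkene should survive.

**Step 10**
Reactants: 20 dibromovinylphenol
Product: 21 2-bromo-4,6-bis[(tert-butyldimethylsilyl)oxy]-7-[(2R)-3-methylbut-3-en-2-yl]benzofuran
Conditions: CuI (5 mol %), K3PO4, THF, 80 °C (sealed)
Reagents that add atoms: none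
Why: An intramolecular Ullmann-type C–O vinylation of the bromide cis to the arene closes the five-membered furan ring, and because only the oxygen next to the side chain is free, the side chain ends up on C7.

**Step 11**
Reactants: 22 3-methylbut-2-enal; 23 ethynylmagnesium bromide
Product: 24 5-methylhex-4-en-1-yn-3-ol (racemic)
Conditions: THF, 0 °C
Reagents that add atoms: none
Why: The alkynyl Grignard reagent adds 1,2 to the enal, and the racemic carbinol centre is erased in step 13.

**Step 12**
Reactants: 21 2-bromobenzofuran; 24 alkynol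
Product: 25 1-{4,6-bis[(tert-butyldimethylsilyl)oxy]-7-[(2R)-3-methylbut-3-en-2-yl]benzofuran-2-yl}-5-methylhex-4-en-1-yn-3-ol (both carbinol epimers)
Conditions: PdCl2(PPh3)2 (3 mol %), CuI (5 mol %), Et3N, THF, 40 °C
Reagents that add atoms: none
Why: In this Sonogashira coupling the C2–Br bond of a benzofuran adds readily to zerovalent palladium, and the aryl silyl ethers tolerate the amine base.

**Step 13**
Reactants: 25 coupled alkynol
Product: 26 1-{4,6-bis[(tert-butyldimethylsilyl)oxy]-7-[(2R)-3-methylbut-3-en-2-yl]benzofuran-2-yl}-5-methylhex-4-en-1-yn-3-one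
Conditions: MnO2, CH2Cl2, rt
Reagents that add atoms: none
Why: MnO2 oxidizes this doubly activated (propargylic and allylic) alcohol under neutral conditions that leave the alkenes and silyl ethers untouched.

**Step 14**
Reactants: 27 methyl acetoacetate; 28 prenyl bromide
Product: 30 methyl 7-methyl-3-oxooct-6-enoate, via acetoacetate dianion 29 (not isolated)
Conditions: NaH, THF, 0 °C; n-BuLi, 0 °C; then 28, 0 °C to rt
Reagents that add atoms: none
Why: In the γ-alkylation of a β-keto ester dianion, the more basic terminal carbanion is the one that attacks prenyl bromide.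

**Step 15**
Reactants: 30 γ-prenylated keto ester
Product: 31 methyl 7-methyl-3-(trimethylsilyloxy)octa-2,6-dienoate (mixture of C2=C3 isomers)
Conditions: TMSCl, Et3N, toluene, rt
Reagents that add atoms: chlorotrimethylsilane, C[Si](C)(C)Cl
Why: O-silylation of the enolized β-keto ester is the first stage of the standard two-stage bis(silyl enol ether) synthesis.

**Step 16**
Reactants: 31 silyl enol ether
Product: 33 (1Z,3Z)-1-methoxy-7-methyl-1,3-bis(trimethylsilyloxy)octa-1,3,6-triene, via lithium dienolate 32 (not isolated)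
Conditions: LDA, THF, −78 °C; then TMSCl, −78 °C to rt
Reagents that add atoms: chlorotrimethylsilane, C[Si](C)(C)Cl
Why: γ-Deprotonation and O-silylation of the ester dienolate give the diene with the prenyl chain trans to C2, so it points outward in the s-cis conformer needed for cycloaddition.

**Step 17**
Reactants: 26 benzofuran-2-yl ynone; 33 bis(silyloxy) diene
Product: 36 2-[3,5-dihydroxy-2-(3-methylbut-2-enoyl)-6-(3-methylbut-2-enyl)phenyl]-4,6-bis[(tert-butyldimethylsilyl)oxy]-7-[(2R)-3-methylbut-3-en-2-yl]benzofuran, via cyclohexadiene adduct 34 (not isolated), via mono-TMS resorcinol 35 (not isolated)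
Conditions: 33 (3 equiv), toluene, 115 °C, sealed tube, argon; then citric acid (cat.), MeOH, rt
Reagents that add atoms: none
Why: In this normal-electron-demand Diels–Alder reaction the prenyl-bearing C4 terminus of 33, which has the largest HOMO coefficient, bonds to the ynone β-carbon (future C1') and the ketene-acetal carbon C1 bonds to the α-carbon (future C6'), in one asynchronous event or as a conjugate addition followed by closure of the allenolate, to give cyclohexa-1,4-diene 34. Loss of MeOSiMe3 from the mixed acetal carbon and enolization give arene 35, and mild methanolysis removes the last TMS group while the aryl TBS ethers stay. The closest known reaction type is the Diels–Alder aromatization of 1-alkoxy-1,3-bis(silyloxy)dienes with acetylenic ketones and esters to give resorcinols. Ring B closes as a six-membered carbocycle by intermolecular [4+2] cycloaddition, which forms both C1'–C2' and C5'–C6'. No lasting stereocentre is created, because both sp3 ring carbons of 34 become aromatic, and the (R)-centre of the side chain is remote and untouched. The step needs regioselectivity, secured by the matched polarization of the diene (donors on C1 and C3) and the ynone carbonyl, and chemoselectivity for the alkyne, secured by the β,β-dimethyl block on the enone and the unactivated nature of the prenyl and isopropenyl alkenes.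

**Step 18**
Reactants: 36 hydroxy enone
Product: 37 5-{4,6-bis[(tert-butyldimethylsilyl)oxy]-7-[(2R)-3-methylbut-3-en-2-yl]benzofuran-2-yl}-7-hydroxy-2,2-dimethyl-6-(3-methylbut-2-enyl)chroman-4-one
Conditions: Et3N, CH2Cl2, rt to 40 °C
Reagents that add atoms: none
Why: In this 6-endo-trig oxa-Michael addition only the C5' OH ortho to the acyl group can reach the β-carbon, and a tertiary amine in a dry aprotic solvent should not cleave the aryl silyl ethers.

**Step 19**
Reactants: 37 7-hydroxychromanone
Product: 38 5-{4,6-bis[(tert-butyldimethylsilyl)oxy]-7-[(2R)-3-methylbut-3-en-2-yl]benzofuran-2-yl}-2,2-dimethyl-6-(3-methylbut-2-enyl)-4-oxochroman-7-yl acetate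
Conditions: Ac2O, pyridine, DMAP (cat.), CH2Cl2, 0 °C
Reagents that add atoms: acetic anhydride, CC(=O)OC(C)=O
Why: Acylation of the only free phenol makes the vinylogous-ester ketone more electrophilic and supplies the acyl group that is lost in the next step.

**Step 20**
Reactants: 38 acetoxychromanone
Product: 41 5-{4,6-bis[(tert-butyldimethylsilyl)oxy]-7-[(2R)-3-methylbut-3-en-2-yl]benzofuran-2-yl}-2,2-dimethyl-6-(3-methylbut-2-enyl)chroman-7-ol, via chromanol acetate 39 (not isolated), via para-quinone methide 40 (not isolated)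
Conditions: NaBH4 (excess), THF–H2O, 0 to 40 °C
Reagents that add atoms: none
Why: In this borohydride deoxygenation of a p-acyloxyaryl ketone, hydride first gives 39, net loss of acetic acid through the freed para-phenoxide gives quinone methide 40, and 1,6-hydride addition gives the methylene group without any acid, so the alkenes are safe and partial silyl loss is harmless before step 21.

**Step 21**
Reactants: 41 bis-TBS chromanol
Product: 42 2-[7-hydroxy-2,2-dimethyl-6-(3-methylbut-2-enyl)chroman-5-yl]-7-[(2R)-3-methylbut-3-en-2-yl]benzofuran-4,6-diol (CNP0325834.1)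
Conditions: TBAF, AcOH, THF, 0 °C
Reagents that add atoms: none
Why: Fluoride desilylation buffered with acetic acid frees both phenols under nearly neutral conditions that neither cyclize the o-alkenylphenols nor touch the stereocentre.

**Compound list**
1 | phloroglucinol | Oc1cc(O)cc(O)c1 | starting material
2 | 1,3,5-tris(methoxymethoxy)benzene | COCOc1cc(OCOC)cc(OCOC)c1 | intermediate
3 | [2,4,6-tris(methoxymethoxy)phenyl]lithium | [Li]c1c(OCOC)cc(OCOC)cc1OCOC | intermediate
4 | 2-[2,4,6-tris(methoxymethoxy)phenyl]-4,4,5,5-tetramethyl-1,3,2-dioxaborolane | CC1(C)OB(OC1(C)C)c1c(OCOC)cc(OCOC)cc1OCOC | intermediate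
5 | 2,4,6-triisopropylbenzoic acid | CC(C)c1cc(C(C)C)c(C(=O)O)c(C(C)C)c1 | starting material
6 | iodoethane | CCI | starting material
7 | ethyl 2,4,6-triisopropylbenzoate | CCOC(=O)c1c(C(C)C)cc(C(C)C)cc1C(C)C | intermediate
8 | (R)-1-lithioethyl 2,4,6-triisopropylbenzoate, (+)-sparteine complex | [Li][C@H](C)OC(=O)c1c(C(C)C)cc(C(C)C)cc1C(C)C | intermediate
9 | lithium [(1R)-1-(2,4,6-triisopropylbenzoyloxy)ethyl][2,4,6-tris(methoxymethoxy)phenyl](pinacolato)borate | [Li+].CC1(C)O[B-](OC1(C)C)([C@H](C)OC(=O)c1c(C(C)C)cc(C(C)C)cc1C(C)C)c1c(OCOC)cc(OCOC)cc1OCOC | intermediate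
10 | (S)-4,4,5,5-tetramethyl-2-{1-[2,4,6-tris(methoxymethoxy)phenyl]ethyl}-1,3,2-dioxaborolane | CC1(C)OB(OC1(C)C)[C@@H](C)c1c(OCOC)cc(OCOC)cc1OCOC | intermediate
11 | 2-bromopropene | C=C(C)Br | starting material
12 | isopropenyllithium | C=C(C)[Li] | intermediate
13 | lithium (prop-1-en-2-yl){(1S)-1-[2,4,6-tris(methoxymethoxy)phenyl]ethyl}(pinacolato)borate | [Li+].C=C(C)[B-]1(OC(C)(C)C(C)(C)O1)[C@@H](C)c1c(OCOC)cc(OCOC)cc1OCOC | intermediate
14 | 2-{(3R)-1-iodo-2-methyl-3-[2,4,6-tris(methoxymethoxy)phenyl]butan-2-yl}-4,4,5,5-tetramethyl-1,3,2-dioxaborolane (C2 unassigned) | ICC(C)(B1OC(C)(C)C(C)(C)O1)[C@@H](C)c1c(OCOC)cc(OCOC)cc1OCOC | intermediate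
15 | (R)-1,3,5-tris(methoxymethoxy)-2-(3-methylbut-3-en-2-yl)benzene | C=C(C)[C@@H](C)c1c(OCOC)cc(OCOC)cc1OCOC | intermediate
16 | {2,4,6-tris(methoxymethoxy)-3-[(2R)-3-methylbut-3-en-2-yl]phenyl}lithium | C=C(C)[C@@H](C)c1c(OCOC)cc(OCOC)c([Li])c1OCOC | intermediate
17 | 2,4,6-tris(methoxymethoxy)-3-[(2R)-3-methylbut-3-en-2-yl]benzaldehyde | C=C(C)[C@@H](C)c1c(OCOC)cc(OCOC)c(C=O)c1OCOC | intermediate
18 | 2,4,6-trihydroxy-3-[(2R)-3-methylbut-3-en-2-yl]benzaldehyde | C=C(C)[C@@H](C)c1c(O)cc(O)c(C=O)c1O | intermediate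
19 | 4,6-bis(TBS-oxy)-2-hydroxy-3-[(2R)-3-methylbut-3-en-2-yl]benzaldehyde | C=C(C)[C@@H](C)c1c(O[Si](C)(C)C(C)(C)C)cc(O[Si](C)(C)C(C)(C)C)c(C=O)c1O | intermediate
20 | 3,5-bis(TBS-oxy)-2-(2,2-dibromovinyl)-6-[(2R)-3-methylbut-3-en-2-yl]phenol | C=C(C)[C@@H](C)c1c(O[Si](C)(C)C(C)(C)C)cc(O[Si](C)(C)C(C)(C)C)c(C=C(Br)Br)c1O | intermediate
21 | 2-bromo-4,6-bis(TBS-oxy)-7-[(2R)-3-methylbut-3-en-2-yl]benzofuran | C=C(C)[C@@H](C)c1c(O[Si](C)(C)C(C)(C)C)cc(O[Si](C)(C)C(C)(C)C)c2cc(Br)oc12 | intermediate
22 | 3-methylbut-2-enal | CC(C)=CC=O | starting material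
23 | ethynylmagnesium bromide | C#C[Mg]Br | starting material
24 | 5-methylhex-4-en-1-yn-3-ol (racemic) | C#CC(O)C=C(C)C | intermediate
25 | 1-{4,6-bis(TBS-oxy)-7-[(2R)-3-methylbut-3-en-2-yl]benzofuran-2-yl}-5-methylhex-4-en-1-yn-3-ol | C=C(C)[C@@H](C)c1c(O[Si](C)(C)C(C)(C)C)cc(O[Si](C)(C)C(C)(C)C)c2cc(C#CC(O)C=C(C)C)oc12 | intermediate
26 | 1-{4,6-bis(TBS-oxy)-7-[(2R)-3-methylbut-3-en-2-yl]benzofuran-2-yl}-5-methylhex-4-en-1-yn-3-one | C=C(C)[C@@H](C)c1c(O[Si](C)(C)C(C)(C)C)cc(O[Si](C)(C)C(C)(C)C)c2cc(C#CC(=O)C=C(C)C)oc12 | intermediate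
27 | methyl acetoacetate | COC(=O)CC(C)=O | starting material
28 | prenyl bromide | CC(C)=CCBr | starting material
29 | methyl acetoacetate dianion (sodium lithium salt) | [Na+].[Li+].COC([O-])=CC(=C)[O-] | intermediate
30 | methyl 7-methyl-3-oxooct-6-enoate | COC(=O)CC(=O)CCC=C(C)C | intermediate
31 | methyl 7-methyl-3-(trimethylsilyloxy)octa-2,6-dienoate | COC(=O)C=C(CCC=C(C)C)O[Si](C)(C)C | intermediate
32 | lithium dienolate of 31 | COC(O[Li])=CC(=CCC=C(C)C)O[Si](C)(C)C | intermediate
33 | (1Z,3Z)-1-methoxy-7-methyl-1,3-bis(trimethylsilyloxy)octa-1,3,6-triene | CO/C(O[Si](C)(C)C)=C/C(O[Si](C)(C)C)=C/CC=C(C)C | intermediate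
34 | cyclohexa-1,4-diene cycloadduct of 26 and 33 (ring sp3 centres unassigned) | C=C(C)[C@@H](C)c1c(O[Si](C)(C)C(C)(C)C)cc(O[Si](C)(C)C(C)(C)C)c2cc(C3=C(C(=O)C=C(C)C)C(OC)(O[Si](C)(C)C)C=C(O[Si](C)(C)C)C3CC=C(C)C)oc12 | intermediate
35 | 3'-O-trimethylsilyl ether of 36 | C=C(C)[C@@H](C)c1c(O[Si](C)(C)C(C)(C)C)cc(O[Si](C)(C)C(C)(C)C)c2cc(-c3c(CC=C(C)C)c(O[Si](C)(C)C)cc(O)c3C(=O)C=C(C)C)oc12 | intermediate
36 | 2-[3,5-dihydroxy-2-(3-methylbut-2-enoyl)-6-prenylphenyl]-4,6-bis(TBS-oxy)-7-[(2R)-3-methylbut-3-en-2-yl]benzofuran | C=C(C)[C@@H](C)c1c(O[Si](C)(C)C(C)(C)C)cc(O[Si](C)(C)C(C)(C)C)c2cc(-c3c(CC=C(C)C)c(O)cc(O)c3C(=O)C=C(C)C)oc12 | intermediate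
37 | 5-{4,6-bis(TBS-oxy)-7-[(2R)-3-methylbut-3-en-2-yl]benzofuran-2-yl}-7-hydroxy-2,2-dimethyl-6-prenylchroman-4-one | C=C(C)[C@@H](C)c1c(O[Si](C)(C)C(C)(C)C)cc(O[Si](C)(C)C(C)(C)C)c2cc(-c3c(CC=C(C)C)c(O)cc4c3C(=O)CC(C)(C)O4)oc12 | intermediate
38 | 7-O-acetate of 37 | C=C(C)[C@@H](C)c1c(O[Si](C)(C)C(C)(C)C)cc(O[Si](C)(C)C(C)(C)C)c2cc(-c3c(CC=C(C)C)c(OC(C)=O)cc4c3C(=O)CC(C)(C)O4)oc12 | intermediate
39 | 4-hydroxychroman-7-yl acetate from 38 (C4 unassigned) | C=C(C)[C@@H](C)c1c(O[Si](C)(C)C(C)(C)C)cc(O[Si](C)(C)C(C)(C)C)c2cc(-c3c(CC=C(C)C)c(OC(C)=O)cc4c3C(O)CC(C)(C)O4)oc12 | intermediate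
40 | para-quinone methide (2,2-dimethyl-2,3-dihydro-7H-chromen-7-one form of ring B) | C=C(C)[C@@H](C)c1c(O[Si](C)(C)C(C)(C)C)cc(O[Si](C)(C)C(C)(C)C)c2cc(C3=C(CC=C(C)C)C(=O)C=C4OC(C)(C)CC=C34)oc12 | intermediate
41 | 5-{4,6-bis(TBS-oxy)-7-[(2R)-3-methylbut-3-en-2-yl]benzofuran-2-yl}-2,2-dimethyl-6-prenylchroman-7-ol | C=C(C)[C@@H](C)c1c(O[Si](C)(C)C(C)(C)C)cc(O[Si](C)(C)C(C)(C)C)c2cc(-c3c(CC=C(C)C)c(O)cc4c3CCC(C)(C)O4)oc12 | intermediate
42 | CNP0325834.1 | C=C(C)[C@@H](C)c1c(O)cc(O)c2cc(-c3c(CC=C(C)C)c(O)cc4c3CCC(C)(C)O4)oc12 | target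

**Totals and risks**

Total step count: 21. Longest linear sequence: 16 steps (1, 2, 4–10, 12, 13, 17–21).

Steps most likely to fail:

1. Step 17. The cycloaddition may be too slow. The β-carbon carries an electron-releasing benzofuranyl group, the diene terminus carries a prenyl chain, and the cross-conjugated enone lowers the electrophilicity of the alkyne. Thermal silyl migration and hydrolysis of the diene may therefore outrun bond formation. The fallback sets out from 21 and comes back at 37. It uses a smaller, more electrophilic acetyl ynone and adds the pyranone carbons afterwards. Sonogashira coupling of 21 with but-3-yn-2-ol should give the benzofuranyl butynol F1, and MnO2 oxidation the benzofuranyl butynone F2. Cycloaddition of F2 with 33 and aromatization as in step 17 should give the ring B 2-hydroxyacetophenone F3. Kabbe condensation of F3 with acetone (pyrrolidine, MeCN, 60 °C) should then give chromanone 37.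

2. Step 4. Formation of the boronate complex at the di-ortho-substituted boron may be slow or reversible, so that the carbenoid decomposes, conversion stays low, or the aryl boronate is protodeboronated. The fallback sets out from 2 and comes back at 15. It lets the hindered aryl group attack an unhindered boron, with stereocontrol from a chiral diol. Methylboronic acid and (S,S)-1,2-dicyclohexylethane-1,2-diol give the methylboronic ester F4. Matteson homologation (LiCHCl2, ZnCl2, −100 °C to rt) gives the (1R)-1-chloroethyl boronic ester F5. Aryllithium 3, made from 2 as in step 2, adds to F5 at −78 °C, and on warming the aryl group displaces chloride with inversion to give the (1S)-benzylic dicyclohexylethanediol boronic ester F6. Under the Zweifel conditions of step 5, F6 should give 15.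

3. Step 20. The reduction may stop at the chromanol stage, or the quinone methide may lose a C3 proton and tautomerize to the 2H-chromene faster than it takes up hydride. The fallback sets out from 37 and comes back at 41. It avoids both cation and quinone methide. Condensation of 37 with tosylhydrazine (EtOH, 70 °C) gives the chromanone tosylhydrazone F7. Reduction with catecholborane (CHCl3, −10 °C) followed by NaOAc·3H2O at reflux releases sulfinate and nitrogen through the diazene and should give 41, the alkenes being inert to catecholborane at this temperature.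

**Further compounds**
F1 | step 17 | 4-{4,6-bis(TBS-oxy)-7-[(2R)-3-methylbut-3-en-2-yl]benzofuran-2-yl}but-3-yn-2-ol | C=C(C)[C@@H](C)c1c(O[Si](C)(C)C(C)(C)C)cc(O[Si](C)(C)C(C)(C)C)c2cc(C#CC(C)O)oc12
F2 | step 17 | 4-{4,6-bis(TBS-oxy)-7-[(2R)-3-methylbut-3-en-2-yl]benzofuran-2-yl}but-3-yn-2-one | C=C(C)[C@@H](C)c1c(O[Si](C)(C)C(C)(C)C)cc(O[Si](C)(C)C(C)(C)C)c2cc(C#CC(C)=O)oc12
F3 | step 17 | 1-[2-{4,6-bis(TBS-oxy)-7-[(2R)-3-methylbut-3-en-2-yl]benzofuran-2-yl}-4,6-dihydroxy-3-(3-methylbut-2-enyl)phenyl]ethanone | C=C(C)[C@@H](C)c1c(O[Si](C)(C)C(C)(C)C)cc(O[Si](C)(C)C(C)(C)C)c2cc(-c3c(CC=C(C)C)c(O)cc(O)c3C(C)=O)oc12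
F4 | step 4 | (4S,5S)-4,5-dicyclohexyl-2-methyl-1,3,2-dioxaborolane | CB1O[C@@H](C2CCCCC2)[C@H](C2CCCCC2)O1
F5 | step 4 | (4S,5S)-2-[(1R)-1-chloroethyl]-4,5-dicyclohexyl-1,3,2-dioxaborolane | C[C@H](Cl)B1O[C@@H](C2CCCCC2)[C@H](C2CCCCC2)O1
F6 | step 4 | (4S,5S)-4,5-dicyclohexyl-2-{(1S)-1-[2,4,6-tris(methoxymethoxy)phenyl]ethyl}-1,3,2-dioxaborolane | C[C@H](B1O[C@@H](C2CCCCC2)[C@H](C2CCCCC2)O1)c1c(OCOC)cc(OCOC)cc1OCOC
F7 | step 20 | 4-methylbenzenesulfonohydrazone of chromanone 37 | C=C(C)[C@@H](C)c1c(O[Si](C)(C)C(C)(C)C)cc(O[Si](C)(C)C(C)(C)C)c2cc(-c3c(CC=C(C)C)c(O)cc4c3C(=NNS(=O)(=O)c5ccc(C)cc5)CC(C)(C)O4)oc12
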